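At late times the gamma run turned down: E read 4.9% at 25.0 h but 3.9% at 30.0 h, after a flat stretch that began at 4.8% at 8.00 h. The drop was 1 percentage point against a scatter of 0.3 points, and it was the direction I expected. I followed one molecule of E. At its fork it may return to D or meet X and leave as Q, and I took the flat stretch as a pre-equilibrium with a slow leak from it.

| flask | L | G | remark | time |
|---|---|---|---|---|
| theta | 0.0096 M | 4 equiv | run made earlier |  |
| gamma | 0.17 M | 4 equiv | run made earlier |  |
| west | 0.012 M | 4.00 equiv |  | 2.5 d |
| north-west | 0.025 M | 4.00 equiv |  | 2.5 d |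
| south-west | 0.050 M | 4.00 equiv |  | 2.5 d |
| east | 0.10 M | 4.00 equiv |  | 2.5 d |
| south-east | 0.20 M | 4.00 equiv |  | 2.5 d |

| run | time / h | E / % |
|---|---|---|
| theta | 2.50 | 0 |
| theta | 6.00 | 0.3 |
| theta | 12.0 | 1.6 |
| theta | 30.0 | 4.1 |
| gamma | 8.00 | 4.8 |
| gamma | 15.0 | 4.8 |
| gamma | 25.0 | 4.9 |
| gamma | 30.0 | 3.9 |

(standard deviation of a reading: 0.3 percentage points)

- steps thought possible: L + G <-> X + J; J + G <-> X + D; D + G <-> X + E; X + E -> Q
- "hardly changes" means that all values lie within two and a half points (for a concentration: within two and a half percent of the largest)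

- [E] at the end for west, north-west, south-west, east, south-east, in this order
- how the row runs (rises, then falls / rises all the way / hardly changes / falls, then rises / falls all the way)

I compared south-east, charged at 0.20 M, with its neighbour gamma, charged at 0.17 M. Both have the same equivalents of G, but south-east runs for 2.5 d. Each listed step joins two species, and at fixed equivalents every concentration scales with c, the starting concentration of L. Percentages should therefore follow the product of c and time, not either one apart. Gamma's last reading came at a product of 5.10 M·h. I called this product the dose S, and I reckoned: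

S = c · t

gamma, last reading: S = 5.10 M·h

south-east, end: S = 12.0 M·h, which is 2.35 times as much

Because south-east takes the larger dose, I expected its percentage of E to end below gamma's last reading, which puts [E] under 0.00780 M.

The forecast gave 5.600 × 10⁻⁴ M, 0.0012 M, 0.0024 M, 0.0042 M and 0.0066 M, concluding “so the row rises throughout”: its shape was rises all the way. Its last value lies under my limit.

The flask gave 6.62 × 10⁻⁴ M, 0.00134 M, 0.00240 M, 0.00386 M and 0.00524 M, so the row rises all the way.

    L + G ⇌ X + J (K = 3.20, k = 1.10 M⁻¹ h⁻¹)
    J + G ⇌ X + D (K = 1.80, k = 0.900 M⁻¹ h⁻¹)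
    D + G ⇌ X + E (K = 0.0690, k = 2.30 M⁻¹ h⁻¹)
    X + E → Q (k = 0.490 M⁻¹ h⁻¹)

South-east thus ended below the forecast's 0.0066 M, holding E at 2.62% of the L charged beside Q at 38.1%. At 1.25 d south-east had taken a dose of 6.00 M·h, equal to the 6.00 M·h of east at its end. The two flasks then stood alike, with E at 3.86% in south-east and 3.86% in east, and Q at 22.0% and 22.0%.

The readings were generated by integration on assumed constants; scatter was added.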